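The earlier runs and the new flask stem from a simulated flask on assumed constants, noise included.

Slowness comes late in these flasks, so I follow the rate of loss of substrate, not the amounts.

in all of them: substrate 20 mM

| flask | coupling partner | remark | time |
|---|---|---|---|
| Saturday's | 26 mM | run made earlier |  |
| Thursday's | 31 mM | run made earlier |  |
| Tuesday's | 47 mM | run made earlier |  |
| dawn | 24.0 mM |  | 5.0 min |
| autumn | 30.0 mM |  | 5.0 min |
| spring | 40.0 mM |  | 5.0 min |

- Saturday's (time / min: mono adduct / %, substrate / %): 0.250: 64, 37; 0.500: 76, 25; 1.00: 82, 16; 2.00: 88, 12; 4.00: 91, 9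
- Thursday's (time / min: mono adduct / %, substrate / %): 0.250: 69, 31; 0.500: 82, 18; 1.00: 92, 9; 2.00: 92, 8; 4.00: 96, 5
- Tuesday's (time / min: mono adduct / %, substrate / %): 0.250: 84, 10; 0.500: 97, 3; 1.00: 95, 0; 2.00: 100, 0; 4.00: 99, 0

(each reading ± 2 percentage points)

- amounts and yields of mono adduct count crystals too
- given per volume of solution although it is solid: crystals
- on the list of suspects stand: substrate + coupling partner -> mono adduct; coupling partner + mono adduct -> bis adduct; crystals <-> mono adduct; coupling partner <-> dormant form

1. mono adduct at the end, in percent of the substrate charged, for each flask in turn (dawn, autumn, spring)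

In Saturday's run the substrate falls at 3.98 min⁻¹ over the first reading, but at 0.144 min⁻¹ between 2.00 min and 4.00 min, which is far slower. I find two factors. Spare partner, meaning partner charged less substrate consumed, falls from 26 mM to 7.80 mM, a factor of 3.33. The rate per mM of spare partner falls from 0.153 mM⁻¹ min⁻¹ to 0.0184 mM⁻¹ min⁻¹, a factor of 8.32. I read this second factor as partner going dormant, a suspect on the list.

Thursday's run gives 0.0196 mM⁻¹ min⁻¹ for the same late figure. I carry the mean, 0.0190 mM⁻¹ min⁻¹, and call it the late constant: the late pseudo-first-order rate of substrate loss divided by spare partner. It is a reading, and it carries the scatter.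

Spare partner tends to 4.00 mM in dawn and 20.0 mM in spring. That gives late rates near 0.0760 min⁻¹ and 0.380 min⁻¹. From 2.00 min to 5.0 min, dawn's substrate then shrinks by a factor of 1.26 and spring's by 3.13. I commit to this much: dawn ends on a slow tail with substrate left, and spring ends close to complete.

The forecast says 90%, 95% and 99%, on a partner loss “which allows a slow tail”.

The flasks give 87.6%, 96.1% and 99.0%, so the forecast stands within its margin.

    substrate + coupling partner → mono adduct (k = 4.20 M⁻¹ s⁻¹)
    coupling partner + mono adduct → bis adduct (k = 0.210 M⁻¹ s⁻¹)
    crystals ⇌ mono adduct, rate k3*(cs3 - [mono adduct]) while solid is left; crystals form when [mono adduct] > cs3 (solubility = 0.490 mM, k = 14.0 s⁻¹)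
    coupling partner ⇌ dormant form (K = 9.80, k = 0.0190 s⁻¹)

In dawn the coupling partner goes to substrate 4.4 times as fast as to dormant form at the start and 2.5 times as fast at 0.133 min, forward step alone; at the end dormant form stands at 5.97 mM and free partner at 1.65% of its charge. The forecast's 99% for spring would be wrong at 50.0 min, where mono adduct stands at 96.7% and bis adduct at 3.28%. From 2.50 min to 5.00 min the late constant comes to 0.0160 mM⁻¹ min⁻¹ in dawn and 0.0207 mM⁻¹ min⁻¹ in autumn, against the carried 0.0190 mM⁻¹ min⁻¹.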